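All runs come from a simulation for an exercise, noise included.

A small charge of starting material was what I had to reckon with: 0.11 M in epsilon against 0.22 M in the ash run, at the same 20 °C.

all flasks: partner 0.198 M; catalyst 7.5 mM
- ash: starting material 0.22 M; second substrate 0.11 M; temperature 20 °C; run made earlier
- epsilon: starting material 0.11 M; second substrate 0.110 M; temperature 20 °C; time 20 h
- alpha: starting material 0.11 M; second substrate 0.110 M; temperature 50 °C; time 20 h
- gamma: starting material 0.11 M; second substrate 0.110 M; temperature −10 °C; time 20 h
- beta: starting material 0.11 M; second substrate 0.110 M; temperature 80 °C; time 20 h

- ash (time / min: target / %): 10.0: 24.1; 20.0: 33.6; 30.0: 37.5; 60.0: 41.9; 120: 41.6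

(each reading ± 0.5 percentage points)

* the best flask by amount of target, in percent of the starting material charged; "all alike" if 1.5 percentage points covers them all (epsilon / alpha / gamma / beta / all alike)
* amount of target at the end, in percent of the starting material charged, epsilon
* amount of target at the end, in percent of the starting material charged, alpha
* amount of target at the end, in percent of the starting material charged, gamma
* amount of target at the end, in percent of the starting material charged, beta

- the earlier runs do not show what temperature does; that part of a forecast is a guess

The ash run stood flat at 41.8%, which is 0.0919 M of target. That amount plus the second substrate, 0.202 M, came close to the 0.198 M of partner, so I guessed that partner was the limiting reagent and that second substrate competed for it. I therefore carried the partner share, the target made per partner charged, which read 46.4% in the ash run.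

A smaller charge competes no better, so keeping that share gave my upper bound, 83.5% for epsilon. A share falling in step with the charge gave my lower bound, 41.8%.

To tighten this, I replaced the falling curve of cA by its mean, 0.174 M in the ash run, and let the odds of partner reaching target follow that mean, at 4.97 M⁻¹. Starting from the lower bound, this gave 54.4%. Repeating it with the new mean gave 51.3%, so the second pass moved my figure by 3.1 percentage points. My own reckoning committed to 51.3%, and I kept the lower bound, since the ash readings end at 120 min, well short of 20 h. Temperature stayed a guess.

The forecast lay inside my bracket but above my own figure at 80% for epsilon, with 73% for alpha, 83% for gamma, 60% for beta and gamma as best, on the view that “side reactions or catalyst death usually ease in the cold”.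

The flasks gave 44.8% in epsilon, 15.4% in alpha, 63.4% in gamma and 6.07% in beta, so gamma held the most.

    2 partner → homo dimer (k = 0.00173 M⁻¹ s⁻¹, Ea = 47.0 kJ mol⁻¹)
    starting material + target → side product (k = 1.32 × 10⁻⁴ M⁻¹ s⁻¹, Ea = 72.0 kJ mol⁻¹)
    second substrate + partner + catalyst → catalyst + second product (k = 0.448 M⁻² s⁻¹, Ea = 37.0 kJ mol⁻¹)
    starting material + partner + catalyst → catalyst + target (k = 0.493 M⁻² s⁻¹, Ea = 40.0 kJ mol⁻¹)
    (constants at 20 °C)

In beta, partner had a half-life of 3.0 min by the second-substrate path at 0.0113 h, far shorter than the 1.44 h half-life of the flask's slowest mode at 20.0 h. At that same 0.0113 h, starting material in beta went to target 8.9 times as fast as to side product. What second product and homo dimer left of the partner gives a share of 34.0% in epsilon, below the ash reading. In beta the share was 29.5%, or 0.0583 M of target made, and at 20.0 h side product held 93.9% of the starting material.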